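**Retrosynthetic overview**
- The last step is hydrogenolysis of eighteen benzyl ethers.
- Upper unit, C3 and C4 (all-cis): from a 4-aryl-flav-3-en-3-ol silyl ether by C4 protonation, then C3 hydride delivery, both anti to the 2-aryl group (stereochemical relay from C2 of taxifolin).
- Key disconnection C4(upper)–C8(middle): Pd-catalysed carbene coupling of a flavan-4-one N-tosylhydrazone with the 8-bromide of the lower dimer. The carbonyl carbon acts as a donor through its diazo form, so two acceptor carbons (C=O and C–Br) are joined.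
- Middle–lower 4β→8 bond: TMSOTf-mediated C4-cation/C8 arylation of two galloylated epicatechin units; the 8-bromine blocks oligomerisation and later serves as the coupling handle.
- No ring is built: the three chroman cores (rings A, B, C) come from (−)-epicatechin (twice) and (+)-taxifolin; lower and middle units are joined first, the upper unit last.

Assumption: the upper unit of the given SMILES is 2,3-cis-3,4-cis (4α) and the middle unit 2,3-cis-3,4-trans (4β); the C=N geometry of the hydrazone is not controlled and does not matter.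

**Route**

Step 1
Reactants: 1 (−)-epicatechin; 2 benzyl bromide
Product: 3 5,7,3',4'-tetra-O-benzyl-(−)-epicatechin
Conditions: BnBr (4.4 equiv), K2CO3, DMF, 0 °C to rt, Ar
Reagents that add atoms: benzyl bromide, BrCc1ccccc1
Why: Williamson ether synthesis in which K2CO3 deprotonates only the four phenols (not the secondary 3-OH), which are benzylated by SN2 on BnBr, leaving C2 and C3 (2R,3R) untouched.

Step 2
Reactants: 3 5,7,3',4'-tetra-O-benzyl-(−)-epicatechin; 4 3,4,5-tris(benzyloxy)benzoic acid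
Product: 5 5,7,3',4'-tetra-O-benzyl-(−)-epicatechin 3-O-(3,4,5-tri-O-benzyl)gallate
Conditions: DCC (1.6 equiv), DMAP (0.3 equiv), CH2Cl2, rt
Reagents that add atoms: 3,4,5-tris(benzyloxy)benzoic acid, OC(=O)c1cc(OCc2ccccc2)c(OCc2ccccc2)c(OCc2ccccc2)c1
Why: Steglich esterification in which the DCC-activated acid is transferred by DMAP to the axial 3-OH, and since no bond to C3 is broken its configuration is retained.

Step 3
Reactants: 5 5,7,3',4'-tetra-O-benzyl-(−)-epicatechin 3-O-(3,4,5-tri-O-benzyl)gallate; 6 2-ethoxyethanol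
Product: 7 5,7,3',4'-tetra-O-benzyl-4β-(2-ethoxyethoxy)epicatechin 3-O-(3,4,5-tri-O-benzyl)gallate (2,3-cis-3,4-trans)
Conditions: DDQ (2 equiv), 2-ethoxyethanol (5 equiv), CH2Cl2, rt
Reagents that add atoms: 2-ethoxyethanol, CCOCCO
Why: DDQ benzylic oxidation in which hydride abstraction from C4 gives the ring-A-stabilised cation, which the alcohol captures on the β face anti to the 3-acyloxy group, setting the 3,4-trans (4β) centre.

Step 4
Reactants: 7 the 4β-(2-ethoxyethoxy) gallate; 8 N-bromosuccinimide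
Product: 9 8-bromo-5,7,3',4'-tetra-O-benzyl-4β-(2-ethoxyethoxy)epicatechin 3-O-(3,4,5-tri-O-benzyl)gallate
Conditions: NBS (1.05 equiv), NaHCO3 (solid), CH2Cl2, −40 to 0 °C
Reagents that add atoms: N-bromosuccinimide, O=C1CCC(=O)N1Br
Why: Electrophilic aromatic bromination (SEAr) at C8 of ring A, the most nucleophilic free arene position (C6 is more hindered, the galloyl and ring B carbons far less activated), under neutral cold conditions that spare the acid-labile 4-ether.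

Step 5
Reactants: 9 the 8-bromo 4β-ether; 5 the benzylated epicatechin gallate (2.5 equiv, excess recovered)
Product: 10 [8-bromo-5,7,3',4'-tetra-O-benzylepicatechin 3-O-(tri-O-benzyl)gallate]-(4β→8)-[5,7,3',4'-tetra-O-benzylepicatechin 3-O-(tri-O-benzyl)gallate]
Conditions: TMSOTf (0.3 equiv), CH2Cl2, −78 to −40 °C; aq NaHCO3
Reagents that add atoms: none
Why: Lewis-acid-mediated Friedel–Crafts flavan coupling in which TMSOTf ionises the 4-ether of 9 to the C4 benzylic cation, which C8 of 5 attacks on the β face anti to the 3-O-galloyl group to give the natural 3,4-trans 4β→8 bond, while the 8-bromine of 9 prevents self-condensation.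

Step 6
Reactants: 11 (+)-taxifolin [(2R,3R)-dihydroquercetin]; 2 benzyl bromide
Product: 12 (2R,3R)-5,7,3',4'-tetra-O-benzyltaxifolin (2,3-trans 3-hydroxyflavan-4-one)
Conditions: BnBr (6 equiv), K2CO3, Bu4NI (0.1 equiv), DMF, rt to 50 °C, Ar
Reagents that add atoms: benzyl bromide, BrCc1ccccc1
Why: Williamson ether synthesis in which all four phenols, including the hydrogen-bonded 5-OH (hence iodide catalysis and gentle warming), are benzylated while the 3-OH stays free and the weak base leaves C2 (2R) intact.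

Step 7
Reactants: 12 tetra-O-benzyltaxifolin; 13 tert-butyldimethylsilyl chloride
Product: 14 (2R,3R)-5,7,3',4'-tetra-O-benzyl-3-O-(tert-butyldimethylsilyl)taxifolin
Conditions: TBSCl (2.5 equiv), imidazole (5 equiv), DMF, 40 °C
Reagents that add atoms: tert-butyldimethylsilyl chloride, CC(C)(C)[Si](C)(C)Cl
Why: Imidazole-promoted silylation of the secondary 3-OH, in which no bond to C3 is broken and imidazole is too weak a base to enolise C3.

Step 8
Reactants: 14 the 3-O-TBS flavan-4-one; 15 p-toluenesulfonyl hydrazide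
Product: 16 N-tosylhydrazone of 14 at C4 (2R; 2,3-trans)
Conditions: TsNHNH2 (1.5 equiv), PPTS (0.1 equiv), EtOH/THF, 65 °C
Reagents that add atoms: p-toluenesulfonyl hydrazide, Cc1ccc(cc1)S(=O)(=O)NN
Why: Acid-catalysed condensation of the ketone with the sulfonyl hydrazide gives the N-tosylhydrazone, the silyl ether tolerating PPTS and both stereocentres staying untouched.

Step 9
Reactants: 16 the N-tosylhydrazone (2 equiv); 10 the 8-bromo dimer bis-gallate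
Product: 18 [(2R)-5,7,3',4'-tetra-O-benzyl-3-(tert-butyldimethylsilyloxy)flav-3-en-4-yl]-(4→8)-[benzylated epicatechin gallate]-(4β→8)-[benzylated epicatechin gallate], via 4-diazoflavan 17 (not isolated)
Conditions: Pd2(dba)3 (5 mol %; dba = dibenzylideneacetone), XPhos (20 mol %), LiOtBu (4.5 equiv), 1,4-dioxane, 100 °C
Reagents that add atoms: none
Why: Barluenga–Valdés cross-coupling in which LiOtBu converts 16 into diazo compound 17 (Bamford–Stevens), whose carbon (the former electrophilic C4 carbonyl carbon) acts as the donor toward the arylpalladium bromide from oxidative addition of 10, giving a palladium carbene that undergoes migratory aryl insertion (C4–C8 bond) and syn β-hydride elimination of H-3 to the silyl enol ether, while C2 is never α to a carbonyl or hydrazone and keeps its 2R configuration (α-alkoxy hydrazones are known to give enol ethers in this coupling and α-stereocentres are known to survive it).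

Step 10
Reactants: 18 the silyl enol ether trimer
Product: 20 protected trimer (upper unit 2,3-cis-3,4-cis with free 3-OH), via flavan-3-one 19 (not isolated)
Conditions: Bu4NF (1.2 equiv), AcOH (1.5 equiv), THF, −40 to 0 °C; then LiBH(s-Bu)3 (5 equiv), −78 °C; aq NH4Cl
Reagents that add atoms: none
Why: Fluoride desilylation gives the C3=C4 enolate regiospecifically, which is protonated at C4 on the β face anti to the pseudo-axial 2-aryl group (A(1,2) strain) to give the 2,4-cis ketone 19, and the bulky hydride then adds to C3 from the same β face anti to both flanking aryl groups (as in the catechin-to-epicatechin ketone reduction and in cis-2,6-disubstituted cyclohexanones), so kinetic enolate protonation followed by diastereoselective trialkylborohydride reduction sets the 4α-aryl and 3α-OH centres.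

Step 11
Reactants: 20 the protected trimer
Product: 21 target (CNP0279403.2)
Conditions: H2 (1 atm), Pd(OH)2/C, THF/MeOH/H2O, rt
Reagents that add atoms: none
Why: Catalytic hydrogenolysis cleaves all eighteen benzyl ethers to toluene without touching the gallate esters, the interflavan bonds or any stereocentre.

**Compound list**

1 | (−)-epicatechin (2R,3R) | Oc1cc(O)c2c(c1)O[C@H](c1ccc(O)c(O)c1)[C@H](O)C2 | starting material
2 | benzyl bromide | BrCc1ccccc1 | starting material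
3 | 5,7,3',4'-tetra-O-benzyl-(−)-epicatechin | O(Cc1ccccc1)c1cc(OCc3ccccc3)c2c(c1)O[C@H](c1ccc(OCc3ccccc3)c(OCc3ccccc3)c1)[C@H](O)C2 | intermediate
4 | 3,4,5-tris(benzyloxy)benzoic acid | OC(=O)c1cc(OCc2ccccc2)c(OCc2ccccc2)c(OCc2ccccc2)c1 | starting material
5 | 5,7,3',4'-tetra-O-benzyl-(−)-epicatechin 3-O-(3,4,5-tri-O-benzyl)gallate | O(Cc1ccccc1)c1cc(OCc3ccccc3)c2c(c1)O[C@H](c1ccc(OCc3ccccc3)c(OCc3ccccc3)c1)[C@H](OC(=O)c1cc(OCc3ccccc3)c(OCc3ccccc3)c(OCc3ccccc3)c1)C2 | intermediate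
6 | 2-ethoxyethanol | CCOCCO | starting material
7 | 4β-(2-ethoxyethoxy) derivative of 5 (2,3-cis-3,4-trans) | O(Cc1ccccc1)c1cc(OCc3ccccc3)c2c(c1)O[C@H](c1ccc(OCc3ccccc3)c(OCc3ccccc3)c1)[C@H](OC(=O)c1cc(OCc3ccccc3)c(OCc3ccccc3)c(OCc3ccccc3)c1)[C@H]2OCCOCC | intermediate
8 | N-bromosuccinimide | O=C1CCC(=O)N1Br | starting material
9 | 8-bromo derivative of 7 | O(Cc1ccccc1)c1cc(OCc3ccccc3)c2c(c1Br)O[C@H](c1ccc(OCc3ccccc3)c(OCc3ccccc3)c1)[C@H](OC(=O)c1cc(OCc3ccccc3)c(OCc3ccccc3)c(OCc3ccccc3)c1)[C@H]2OCCOCC | intermediate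
10 | 8-bromo dimer bis-gallate, upper unit linked 4β→8 to the lower unit | O(Cc1ccccc1)c1cc(OCc3ccccc3)c2c(c1Br)O[C@H](c1ccc(OCc3ccccc3)c(OCc3ccccc3)c1)[C@H](OC(=O)c1cc(OCc3ccccc3)c(OCc3ccccc3)c(OCc3ccccc3)c1)[C@H]2c1c(OCc3ccccc3)cc(OCc3ccccc3)c2c1O[C@H](c1ccc(OCc3ccccc3)c(OCc3ccccc3)c1)[C@H](OC(=O)c1cc(OCc3ccccc3)c(OCc3ccccc3)c(OCc3ccccc3)c1)C2 | intermediate
11 | (+)-taxifolin (2R,3R) | Oc1cc(O)c2c(c1)O[C@H](c1ccc(O)c(O)c1)[C@@H](O)C2=O | starting material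
12 | (2R,3R)-5,7,3',4'-tetra-O-benzyltaxifolin | O(Cc1ccccc1)c1cc(OCc3ccccc3)c2c(c1)O[C@H](c1ccc(OCc3ccccc3)c(OCc3ccccc3)c1)[C@@H](O)C2=O | intermediate
13 | tert-butyldimethylsilyl chloride | CC(C)(C)[Si](C)(C)Cl | starting material
14 | (2R,3R)-5,7,3',4'-tetra-O-benzyl-3-O-TBS-taxifolin | O(Cc1ccccc1)c1cc(OCc3ccccc3)c2c(c1)O[C@H](c1ccc(OCc3ccccc3)c(OCc3ccccc3)c1)[C@@H](O[Si](C)(C)C(C)(C)C)C2=O | intermediate
15 | p-toluenesulfonyl hydrazide | Cc1ccc(cc1)S(=O)(=O)NN | starting material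
16 | C4 N-tosylhydrazone of 14 (2R; 2,3-trans) | O(Cc1ccccc1)c1cc(OCc3ccccc3)c2c(c1)O[C@H](c1ccc(OCc3ccccc3)c(OCc3ccccc3)c1)[C@@H](O[Si](C)(C)C(C)(C)C)C2=NNS(=O)(=O)c1ccc(C)cc1 | intermediate
17 | 4-diazo-5,7,3',4'-tetra-O-benzyl-3-O-TBS-flavan (2R; 2,3-trans) | O(Cc1ccccc1)c1cc(OCc3ccccc3)c2c(c1)O[C@H](c1ccc(OCc3ccccc3)c(OCc3ccccc3)c1)[C@@H](O[Si](C)(C)C(C)(C)C)C2=[N+]=[N-] | intermediate (not isolated)
18 | silyl enol ether trimer: (2R)-3-TBSO-flav-3-ene upper unit, C4 bonded to C8 of the middle unit | O(Cc1ccccc1)c1cc(OCc3ccccc3)c2c(c1)O[C@H](c1ccc(OCc3ccccc3)c(OCc3ccccc3)c1)C(O[Si](C)(C)C(C)(C)C)=C2c1c(OCc3ccccc3)cc(OCc3ccccc3)c2c1O[C@H](c1ccc(OCc3ccccc3)c(OCc3ccccc3)c1)[C@H](OC(=O)c1cc(OCc3ccccc3)c(OCc3ccccc3)c(OCc3ccccc3)c1)[C@H]2c1c(OCc3ccccc3)cc(OCc3ccccc3)c2c1O[C@H](c1ccc(OCc3ccccc3)c(OCc3ccccc3)c1)[C@H](OC(=O)c1cc(OCc3ccccc3)c(OCc3ccccc3)c(OCc3ccccc3)c1)C2 | intermediate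
19 | flavan-3-one trimer, upper unit 2,4-cis (2α-aryl, 4α-aryl) | O(Cc1ccccc1)c1cc(OCc3ccccc3)c2c(c1)O[C@H](c1ccc(OCc3ccccc3)c(OCc3ccccc3)c1)C(=O)[C@@H]2c1c(OCc3ccccc3)cc(OCc3ccccc3)c2c1O[C@H](c1ccc(OCc3ccccc3)c(OCc3ccccc3)c1)[C@H](OC(=O)c1cc(OCc3ccccc3)c(OCc3ccccc3)c(OCc3ccccc3)c1)[C@H]2c1c(OCc3ccccc3)cc(OCc3ccccc3)c2c1O[C@H](c1ccc(OCc3ccccc3)c(OCc3ccccc3)c1)[C@H](OC(=O)c1cc(OCc3ccccc3)c(OCc3ccccc3)c(OCc3ccccc3)c1)C2 | intermediate (not isolated)
20 | octadeca-O-benzyl target: upper unit all-cis with free 3-OH, linked 4α→8; middle unit linked 4β→8 | O(Cc1ccccc1)c1cc(OCc3ccccc3)c2c(c1)O[C@H](c1ccc(OCc3ccccc3)c(OCc3ccccc3)c1)[C@H](O)[C@@H]2c1c(OCc3ccccc3)cc(OCc3ccccc3)c2c1O[C@H](c1ccc(OCc3ccccc3)c(OCc3ccccc3)c1)[C@H](OC(=O)c1cc(OCc3ccccc3)c(OCc3ccccc3)c(OCc3ccccc3)c1)[C@H]2c1c(OCc3ccccc3)cc(OCc3ccccc3)c2c1O[C@H](c1ccc(OCc3ccccc3)c(OCc3ccccc3)c1)[C@H](OC(=O)c1cc(OCc3ccccc3)c(OCc3ccccc3)c(OCc3ccccc3)c1)C2 | intermediate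
21 | target | O=C(O[C@@H]1[C@@H](c2c(O)cc(O)c3c2O[C@H](c2ccc(O)c(O)c2)[C@H](OC(=O)c2cc(O)c(O)c(O)c2)C3)c2c(O)cc(O)c([C@@H]3c4c(O)cc(O)cc4O[C@H](c4ccc(O)c(O)c4)[C@@H]3O)c2O[C@@H]1c1ccc(O)c(O)c1)c1cc(O)c(O)c(O)c1 | target

**Step count**

Total: 11 steps. Longest linear sequence: 8 steps (1, 2, 3, 4, 5, 9, 10, 11).

**Steps most likely to fail, with fallbacks**

Step 9. The coupling joins two di-ortho-substituted carbons, and the slow, encumbered arylpalladium may lose to 1,2-hydride shift of 17 (to the aryl-free 3-silyloxyflav-3-ene). The fallback sets out from 3, 5 and 7 and returns at 18; it makes the bond with classical polarity and the wrong C4 configuration, which the endgame then corrects. Compound 3 is oxidised with DDQ and 2-ethoxyethanol to 5,7,3',4'-tetra-O-benzyl-4β-(2-ethoxyethoxy)epicatechin F1. Compound 7 is condensed with excess 5 (TMSOTf, −78 °C) to the bromine-free dimer bis-gallate F2. TMSOTf coupling of F1 with excess F2 (C8 of the upper unit of F2 attacks the C4 cation anti to the 3-OH) gives the all-4β→8 trimer alcohol F3. Dess–Martin oxidation gives the 4β-aryl flavan-3-one F4 (2,4-trans). Enol silylation toward the doubly benzylic C4 (TBSOTf, Et3N, CH2Cl2, 0 °C) erases C4 and delivers 18.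

Step 10. The hindered 2,2-diaryl enol may ketonise slowly, so the hydride would only deprotonate it; acetate could also epimerise C2 or C4 of 19 before reduction. The fallback sets out from 18 and returns at 20. Ionic hydrogenation (CF3CO2H, Et3SiH, CH2Cl2, −40 °C) protonates C4 and transfers hydride to the C3 silyloxocarbenium ion, both anti to the 2-aryl group, with no free ketone or enolate. This gives the all-cis 3-O-TBS trimer F5, which HF·pyridine in THF desilylates to 20.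

Step 6. The chelated 5-OH resists benzylation, and warm carbonate can open ring C through C3 enolisation, which would erode C2. The fallback sets out from 3 and returns at 18. Compound 3 is silylated (TBSCl, imidazole) to 3-O-TBS-tetra-O-benzylepicatechin F6. DDQ in wet CH2Cl2 gives the 4β-alcohol F7. Dess–Martin oxidation gives the 2,3-cis 3-silyloxyflavan-4-one F8. TsNHNH2 gives its tosylhydrazone F9. Under the step 9 conditions F9, through the 2,3-cis diazo compound F10, gives 18, because C3 becomes planar.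

Further compounds
F1 | step 9 | 5,7,3',4'-tetra-O-benzyl-4β-(2-ethoxyethoxy)-(−)-epicatechin | O(Cc1ccccc1)c1cc(OCc3ccccc3)c2c(c1)O[C@H](c1ccc(OCc3ccccc3)c(OCc3ccccc3)c1)[C@H](O)[C@H]2OCCOCC
F2 | step 9 | bromine-free dimer bis-gallate (10 with H at C8) | O(Cc1ccccc1)c1cc(OCc3ccccc3)c2c(c1)O[C@H](c1ccc(OCc3ccccc3)c(OCc3ccccc3)c1)[C@H](OC(=O)c1cc(OCc3ccccc3)c(OCc3ccccc3)c(OCc3ccccc3)c1)[C@H]2c1c(OCc3ccccc3)cc(OCc3ccccc3)c2c1O[C@H](c1ccc(OCc3ccccc3)c(OCc3ccccc3)c1)[C@H](OC(=O)c1cc(OCc3ccccc3)c(OCc3ccccc3)c(OCc3ccccc3)c1)C2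
F3 | step 9 | benzylated trimer alcohol with 4β→8 upper linkage (C4 epimer of 20) | O(Cc1ccccc1)c1cc(OCc3ccccc3)c2c(c1)O[C@H](c1ccc(OCc3ccccc3)c(OCc3ccccc3)c1)[C@H](O)[C@H]2c1c(OCc3ccccc3)cc(OCc3ccccc3)c2c1O[C@H](c1ccc(OCc3ccccc3)c(OCc3ccccc3)c1)[C@H](OC(=O)c1cc(OCc3ccccc3)c(OCc3ccccc3)c(OCc3ccccc3)c1)[C@H]2c1c(OCc3ccccc3)cc(OCc3ccccc3)c2c1O[C@H](c1ccc(OCc3ccccc3)c(OCc3ccccc3)c1)[C@H](OC(=O)c1cc(OCc3ccccc3)c(OCc3ccccc3)c(OCc3ccccc3)c1)C2
F4 | step 9 | flavan-3-one trimer with 4β-aryl upper unit (2,4-trans; C4 epimer of 19) | O(Cc1ccccc1)c1cc(OCc3ccccc3)c2c(c1)O[C@H](c1ccc(OCc3ccccc3)c(OCc3ccccc3)c1)C(=O)[C@H]2c1c(OCc3ccccc3)cc(OCc3ccccc3)c2c1O[C@H](c1ccc(OCc3ccccc3)c(OCc3ccccc3)c1)[C@H](OC(=O)c1cc(OCc3ccccc3)c(OCc3ccccc3)c(OCc3ccccc3)c1)[C@H]2c1c(OCc3ccccc3)cc(OCc3ccccc3)c2c1O[C@H](c1ccc(OCc3ccccc3)c(OCc3ccccc3)c1)[C@H](OC(=O)c1cc(OCc3ccccc3)c(OCc3ccccc3)c(OCc3ccccc3)c1)C2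
F5 | step 10 | 3-O-TBS ether of 20 (upper unit all-cis) | O(Cc1ccccc1)c1cc(OCc3ccccc3)c2c(c1)O[C@H](c1ccc(OCc3ccccc3)c(OCc3ccccc3)c1)[C@H](O[Si](C)(C)C(C)(C)C)[C@@H]2c1c(OCc3ccccc3)cc(OCc3ccccc3)c2c1O[C@H](c1ccc(OCc3ccccc3)c(OCc3ccccc3)c1)[C@H](OC(=O)c1cc(OCc3ccccc3)c(OCc3ccccc3)c(OCc3ccccc3)c1)[C@H]2c1c(OCc3ccccc3)cc(OCc3ccccc3)c2c1O[C@H](c1ccc(OCc3ccccc3)c(OCc3ccccc3)c1)[C@H](OC(=O)c1cc(OCc3ccccc3)c(OCc3ccccc3)c(OCc3ccccc3)c1)C2
F6 | step 6 | 5,7,3',4'-tetra-O-benzyl-3-O-TBS-(−)-epicatechin | O(Cc1ccccc1)c1cc(OCc3ccccc3)c2c(c1)O[C@H](c1ccc(OCc3ccccc3)c(OCc3ccccc3)c1)[C@H](O[Si](C)(C)C(C)(C)C)C2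
F7 | step 6 | 4β-hydroxy derivative of F6 (2,3-cis-3,4-trans) | O(Cc1ccccc1)c1cc(OCc3ccccc3)c2c(c1)O[C@H](c1ccc(OCc3ccccc3)c(OCc3ccccc3)c1)[C@H](O[Si](C)(C)C(C)(C)C)[C@H]2O
F8 | step 6 | 2,3-cis-5,7,3',4'-tetra-O-benzyl-3-(TBS-oxy)flavan-4-one (C3 epimer of 14) | O(Cc1ccccc1)c1cc(OCc3ccccc3)c2c(c1)O[C@H](c1ccc(OCc3ccccc3)c(OCc3ccccc3)c1)[C@H](O[Si](C)(C)C(C)(C)C)C2=O
F9 | step 6 | C4 N-tosylhydrazone of F8 (2,3-cis) | O(Cc1ccccc1)c1cc(OCc3ccccc3)c2c(c1)O[C@H](c1ccc(OCc3ccccc3)c(OCc3ccccc3)c1)[C@H](O[Si](C)(C)C(C)(C)C)C2=NNS(=O)(=O)c1ccc(C)cc1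
F10 | step 6 | 2,3-cis 4-diazo compound from F9 (C3 epimer of 17) | O(Cc1ccccc1)c1cc(OCc3ccccc3)c2c(c1)O[C@H](c1ccc(OCc3ccccc3)c(OCc3ccccc3)c1)[C@H](O[Si](C)(C)C(C)(C)C)C2=[N+]=[N-]
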